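## Retrosynthetic overview

1. The target carries two acid-labile Me2C=CH ends beside free phenols: the 4-methylpent-3-enyl chain on cyclohexene C1 and the prenyl group on the benzoyl ring between its 2-OH and 4-OH. Both are therefore made last, by double cross-metathesis of the bis(vinyl) octaphenol 28 with 2-methylbut-2-ene (29).
2. 28 comes from its heptakis-MOM ether 27 by acid methanolysis. The flavanone C2–aryl bond of 27 is set by Rh-catalysed asymmetric 1,4-addition of boronic acid 13 to the chromone of 26.
3. The cyclohexene ring of 26 is formed by an exo-selective, chiral-borate Diels–Alder reaction of 2'-hydroxychalcone 8 with chromone diene 25 (three stereocentres).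
4. 8 comes from 2,4-dihydroxyacetophenone (allyl group by Claisen rearrangement) and aldehyde 7. 25 comes from 5,7-dihydroxychromone (C6 iodination ortho to the chelated 5-OH) and dienyl MIDA boronate 24.
5. Ring order: pyranone ring bought (its O1 lies para to C6, so no 6/8 ambiguity arises), cyclohexene ring in step 14, no ring in the key step.

Key step: step 17

Assumption: the ligand hand given ((S)-MeO-F12-BIPHEP in step 15) is that expected by analogy for the drawn configuration; the mirror-image ligand is taken if a first run shows the opposite sense. In step 14 the hand of VANOL that delivers the drawn enantiomer is taken, as established by a first run.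

Ring numbering used for the cyclohexene: C1 = alkene carbon bearing the side chain, C2 = alkene CH, C3 = CH bearing the chromone/flavanone, C4 = CH bearing the aroyl group, C5 = CH bearing the 2,4-dioxygenated phenyl, C6 = CH2. The target is (3R,4R,5S), all-trans, with (2S) at the flavanone.

## Route

Step 1
Reactants: 1 2,4-dihydroxyacetophenone; 2 allyl bromide
Product: 3 1-[2-hydroxy-4-(prop-2-enyloxy)phenyl]ethanone
Conditions: K2CO3, acetone, reflux
Reagents that add atoms: none
Why: Williamson etherification goes to the 4-OH because the 2-OH is hydrogen-bonded to the acetyl carbonyl and much less nucleophilic.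

Step 2
Reactants: 3 1-[2-hydroxy-4-(prop-2-enyloxy)phenyl]ethanone
Product: 4 1-[2,4-dihydroxy-3-(prop-2-enyl)phenyl]ethanone
Conditions: PhNEt2, 200 °C, Ar
Reagents that add atoms: none
Why: The aromatic Claisen rearrangement ([3,3]-sigmatropic shift, then tautomerisation) delivers the allyl group to C3 between the two oxygens, the preferred site for 4-allyloxy-2-hydroxyaryl ketones.

Step 3
Reactants: 4 1-[2,4-dihydroxy-3-(prop-2-enyl)phenyl]ethanone
Product: 5 1-[2-hydroxy-4-(methoxymethoxy)-3-(prop-2-enyl)phenyl]ethanone
Conditions: MOMCl (1.1 equiv), i-Pr2NEt, CH2Cl2, 0 °C to rt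
Reagents that add atoms: chloromethyl methyl ether, COCCl
Why: MOM ether formation is chemoselective for the non-chelated 4-OH, and the 2-OH stays free for later boron chelation.

Step 4
Reactants: 6 2,4-dihydroxybenzaldehyde
Product: 7 2,4-bis(methoxymethoxy)benzaldehyde
Conditions: NaH (2.4 equiv), MOMCl (2.4 equiv), DMF, 0 °C to rt
Reagents that add atoms: chloromethyl methyl ether, COCCl
Why: O-alkylation of both sodium phenoxides (Williamson type) also protects the chelated 2-OH.

Step 5
Reactants: 5 1-[2-hydroxy-4-(methoxymethoxy)-3-(prop-2-enyl)phenyl]ethanone; 7 2,4-bis(methoxymethoxy)benzaldehyde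
Product: 8 (E)-1-[2-hydroxy-4-(methoxymethoxy)-3-(prop-2-enyl)phenyl]-3-[2,4-bis(methoxymethoxy)phenyl]prop-2-en-1-one
Conditions: KOH, EtOH/H2O, rt, 48 h
Reagents that add atoms: none
Why: Claisen–Schmidt aldol condensation gives the thermodynamic E-enone; MOM ethers and the allyl group are inert to aqueous-ethanolic KOH at rt.

Step 6
Reactants: 9 4-bromobenzene-1,3-diol
Product: 10 1-bromo-2,4-bis(methoxymethoxy)benzene
Conditions: MOMCl (2.5 equiv), i-Pr2NEt, CH2Cl2, 0 °C to rt
Reagents that add atoms: chloromethyl methyl ether, COCCl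
Why: Straightforward MOM etherification of two unhindered phenols.

Step 7
Reactants: 10 1-bromo-2,4-bis(methoxymethoxy)benzene
Product: 13 [2,4-bis(methoxymethoxy)phenyl]boronic acid, via aryllithium 11 (not isolated), via lithium aryltriisopropoxyborate 12 (not isolated)
Conditions: n-BuLi, THF, −78 °C; B(Oi-Pr)3, −78 °C to rt; 1 M HCl to pH 5–6, 0 °C
Reagents that add atoms: triisopropyl borate, CC(C)OB(OC(C)C)OC(C)C; water, O
Why: Bromine–lithium exchange and borylation fix boron at the former C–Br carbon, and the brief near-neutral hydrolysis spares the MOM ethers.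

Step 8
Reactants: 14 5,7-dihydroxy-4H-chromen-4-one
Product: 15 5-hydroxy-7-(methoxymethoxy)-4H-chromen-4-one
Conditions: MOMCl (1.1 equiv), i-Pr2NEt, CH2Cl2/DMF, 0 °C to rt
Reagents that add atoms: chloromethyl methyl ether, COCCl
Why: MOM etherification is selective for the acidic 7-OH (vinylogous acid), while the 5-OH is held in a hydrogen bond to C4=O.

Step 9
Reactants: 15 5-hydroxy-7-(methoxymethoxy)-4H-chromen-4-one
Product: 16 5-hydroxy-6-iodo-7-(methoxymethoxy)-4H-chromen-4-one
Conditions: NIS (1.05 equiv), DMF, rt, dark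
Reagents that add atoms: N-iodosuccinimide, O=C1CCC(=O)N1I
Why: Electrophilic aromatic iodination of 5-hydroxy-7-alkoxy chromones and flavones goes ortho to the chelated 5-OH (C6), and since O1 is already fixed para to C6 the 6-substitution pattern is locked.

Step 10
Reactants: 16 5-hydroxy-6-iodo-7-(methoxymethoxy)-4H-chromen-4-one
Product: 17 6-iodo-5,7-bis(methoxymethoxy)-4H-chromen-4-one
Conditions: NaH (1.2 equiv), MOMCl (1.5 equiv), DMF, 0 °C to rt
Reagents that add atoms: chloromethyl methyl ether, COCCl
Why: The sodium phenoxide of the hindered, chelated 5-OH is alkylated by MOMCl (Williamson type), which removes the only acidic proton before the cross-coupling and the boron-mediated cycloaddition.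

Step 11
Reactants: 18 2,3-dibromoprop-1-ene; 19 allylmagnesium bromide
Product: 20 2-bromohexa-1,5-diene
Conditions: Et2O, 0 °C to rt
Reagents that add atoms: none
Why: The allyl Grignard reagent displaces the allylic bromide (SN2 and SN2′ give the same product) and leaves the vinylic C–Br bond intact.

Step 12
Reactants: 20 2-bromohexa-1,5-diene; 21 (E)-(2-bromoethenyl)boronic acid MIDA ester
Product: 24 (E)-(3-methylidenehepta-1,6-dien-1-yl)boronic acid MIDA ester, via hexa-1,5-dien-2-ylmagnesium bromide 22 (not isolated), via hexa-1,5-dien-2-ylzinc chloride 23 (not isolated)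
Conditions: Mg, THF, rt; ZnCl2, THF, 0 °C; then 21, Pd(OAc)2/SPhos (cat.), THF, rt
Reagents that add atoms: none
Why: Negishi coupling of the alkenylzinc with the alkenyl bromide proceeds with retention of the E geometry, and the sp3-hybridised boron of the MIDA boronate does not transmetalate under anhydrous conditions.

Step 13
Reactants: 17 6-iodo-5,7-bis(methoxymethoxy)-4H-chromen-4-one; 24 (E)-(3-methylidenehepta-1,6-dien-1-yl)boronic acid MIDA ester
Product: 25 6-[(1E)-3-methylidenehepta-1,6-dien-1-yl]-5,7-bis(methoxymethoxy)-4H-chromen-4-one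
Conditions: Pd(OAc)2 (5 mol %), SPhos (10 mol %), 3 M aq K3PO4, dioxane, 60 °C, BHT (trace)
Reagents that add atoms: none
Why: Suzuki–Miyaura coupling with slow release of the sensitive dienylboronic acid couples the di-ortho-substituted aryl iodide with retention of the E alkene, the biaryl phosphine coping with the hindered position.

Step 14
Reactants: 8 (E)-1-[2-hydroxy-4-(methoxymethoxy)-3-(prop-2-enyl)phenyl]-3-[2,4-bis(methoxymethoxy)phenyl]prop-2-en-1-one; 25 6-[(1E)-3-methylidenehepta-1,6-dien-1-yl]-5,7-bis(methoxymethoxy)-4H-chromen-4-one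
Product: 26 6-{(3R,4R,5S)-1-(but-3-enyl)-4-[2-hydroxy-4-(methoxymethoxy)-3-(prop-2-enyl)benzoyl]-5-[2,4-bis(methoxymethoxy)phenyl]cyclohex-1-en-3-yl}-5,7-bis(methoxymethoxy)-4H-chromen-4-one (all-trans)
Conditions: VANOL (25 mol %, whichever enantiomer leads to the 3R,4R,5S cycloadduct), B(OPh)3 (20 mol %), 4 Å MS, PhCF3, rt to 40 °C; chromatographic removal of any endo isomer
Reagents that add atoms: none
Why: Chiral-borate-promoted Diels–Alder reaction of a 2'-hydroxychalcone: the E-chalcone fixes 4,5-trans, the exo transition state (the 2,6-bis(alkoxy)aryl diene terminus kept away from the boron-chelated aroyl group) should give 3,4-trans, the borate bound to the 2'-O/C=O chelate shields one enone face and so sets the absolute configuration, and the regiochemistry follows from matching the aryl-bearing diene terminus with the enone α-carbon.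

Step 15
Reactants: 26 all-trans chromone cycloadduct; 13 [2,4-bis(methoxymethoxy)phenyl]boronic acid
Product: 27 (2S)-6-{(3R,4R,5S)-1-(but-3-enyl)-4-[2-hydroxy-4-(methoxymethoxy)-3-(prop-2-enyl)benzoyl]-5-[2,4-bis(methoxymethoxy)phenyl]cyclohex-1-en-3-yl}-5,7-bis(methoxymethoxy)-2-[2,4-bis(methoxymethoxy)phenyl]chroman-4-one
Conditions: [Rh(OH)((S)-MeO-F12-BIPHEP)]2 (5 mol % Rh), 13 (4 equiv), CH2Cl2/H2O, 25 °C
Reagents that add atoms: none
Why: Rh-catalysed asymmetric 1,4-addition of an arylboronic acid to a chromone (Hayashi–Miyaura type) inserts the aryl–Rh into C2=C3 on the face chosen by the bisphosphine, giving (2S) under catalyst control; the base-free conditions should suppress retro-oxa-Michael opening, and the isolated alkenes and the aryl ketone are not acceptors.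

Step 16
Reactants: 27 heptakis-MOM flavanone
Product: 28 (2S)-6-{(3R,4R,5S)-1-(but-3-enyl)-4-[2,4-dihydroxy-3-(prop-2-enyl)benzoyl]-5-(2,4-dihydroxyphenyl)cyclohex-1-en-3-yl}-5,7-dihydroxy-2-(2,4-dihydroxyphenyl)chroman-4-one
Conditions: 3 M aq HCl/MeOH/THF (1:3:1), 40 °C, monitored; NaHCO3 to pH 6
Reagents that add atoms: none
Why: Acid-catalysed acetal methanolysis removes all seven MOM ethers while no dimethylvinyl group is yet present; the monosubstituted alkenes do not ionise under these conditions, and the ring alkene should survive because bridging by the ortho-phenol would force all three ring substituents axial.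

Step 17
Reactants: 28 bis(vinyl) octaphenol; 29 2-methylbut-2-ene
Product: 30 CNP0256494.1
Conditions: Hoveyda–Grubbs II (2 × 5 mol %), 29 (large excess)/EtOAc, 1,4-benzoquinone (10 mol %), 40 °C, sealed tube, Ar
Reagents that add atoms: none
Why: Olefin cross-metathesis by the Chauvin cycle: the Ru alkylidene adds to each CH=CH2 group, and cycloreversion of the ruthenacyclobutanes with excess 29 exchanges the terminal CH2 for CMe2 and releases propene. The closest known reaction type is the conversion of aryl allyl groups and other terminal alkenes into prenyl-type alkenes with 2-methylbut-2-ene, which tolerates free phenols. No ring is closed and no stereocentre is formed, and the new trisubstituted alkenes have no E/Z element. The step needs chemoselectivity for the two monosubstituted alkenes over the C1=C2 ring alkene; the ring alkene is trisubstituted and flanked by C3 and C6, so it does not enter the cycle, and the product alkenes are likewise too hindered to react on. The large excess of 29 suppresses homodimerisation and macrocyclisation, and benzoquinone suppresses Ru–H migration of the allyl double bond. The neutral conditions leave the flavanone C2, the ketone α-centre C4 and the new dimethylvinyl groups beside the ortho-phenols untouched.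

## Compound list

1 | 2,4-dihydroxyacetophenone | CC(=O)c1ccc(O)cc1O | starting material
2 | allyl bromide | C=CCBr | starting material
3 | 1-[2-hydroxy-4-(prop-2-enyloxy)phenyl]ethanone | CC(=O)c1ccc(OCC=C)cc1O | intermediate
4 | 1-[2,4-dihydroxy-3-(prop-2-enyl)phenyl]ethanone | CC(=O)c1ccc(O)c(CC=C)c1O | intermediate
5 | 1-[2-hydroxy-4-(methoxymethoxy)-3-(prop-2-enyl)phenyl]ethanone | CC(=O)c1ccc(OCOC)c(CC=C)c1O | intermediate
6 | 2,4-dihydroxybenzaldehyde | O=Cc1ccc(O)cc1O | starting material
7 | 2,4-bis(methoxymethoxy)benzaldehyde | O=Cc1ccc(OCOC)cc1OCOC | intermediate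
8 | (E)-1-[2-hydroxy-4-(methoxymethoxy)-3-(prop-2-enyl)phenyl]-3-[2,4-bis(methoxymethoxy)phenyl]prop-2-en-1-one | C=CCc1c(OCOC)ccc(C(=O)/C=C/c2ccc(OCOC)cc2OCOC)c1O | intermediate
9 | 4-bromobenzene-1,3-diol | Oc1ccc(Br)c(O)c1 | starting material
10 | 1-bromo-2,4-bis(methoxymethoxy)benzene | COCOc1ccc(Br)c(OCOC)c1 | intermediate
11 | [2,4-bis(methoxymethoxy)phenyl]lithium | [Li]c1ccc(OCOC)cc1OCOC | intermediate
12 | lithium [2,4-bis(methoxymethoxy)phenyl]triisopropoxyborate | [Li+].CC(C)O[B-](OC(C)C)(OC(C)C)c1ccc(OCOC)cc1OCOC | intermediate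
13 | [2,4-bis(methoxymethoxy)phenyl]boronic acid | OB(O)c1ccc(OCOC)cc1OCOC | intermediate
14 | 5,7-dihydroxy-4H-chromen-4-one | O=c1ccoc2cc(O)cc(O)c12 | starting material
15 | 5-hydroxy-7-(methoxymethoxy)-4H-chromen-4-one | O=c1ccoc2cc(OCOC)cc(O)c12 | intermediate
16 | 5-hydroxy-6-iodo-7-(methoxymethoxy)-4H-chromen-4-one | O=c1ccoc2cc(OCOC)c(I)c(O)c12 | intermediate
17 | 6-iodo-5,7-bis(methoxymethoxy)-4H-chromen-4-one | O=c1ccoc2cc(OCOC)c(I)c(OCOC)c12 | intermediate
18 | 2,3-dibromoprop-1-ene | C=C(Br)CBr | starting material
19 | allylmagnesium bromide | C=CC[Mg]Br | starting material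
20 | 2-bromohexa-1,5-diene | C=CCCC(Br)=C | intermediate
21 | (E)-(2-bromoethenyl)boronic acid MIDA ester | Br/C=C/[B-]12OC(=O)C[N+]1(C)CC(=O)O2 | starting material
22 | hexa-1,5-dien-2-ylmagnesium bromide | C=CCCC(=C)[Mg]Br | intermediate
23 | hexa-1,5-dien-2-ylzinc chloride | C=CCCC(=C)[Zn]Cl | intermediate
24 | (E)-(3-methylidenehepta-1,6-dien-1-yl)boronic acid MIDA ester | C=CCCC(=C)/C=C/[B-]12OC(=O)C[N+]1(C)CC(=O)O2 | intermediate
25 | 6-[(1E)-3-methylidenehepta-1,6-dien-1-yl]-5,7-bis(methoxymethoxy)-4H-chromen-4-one | C=CCCC(=C)/C=C/c1c(OCOC)cc2occc(=O)c2c1OCOC | intermediate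
26 | all-trans (3R,4R,5S) chromone cycloadduct | C=CCCC1=C[C@@H](c2c(OCOC)cc3occc(=O)c3c2OCOC)[C@H](C(=O)c2ccc(OCOC)c(CC=C)c2O)[C@@H](c2ccc(OCOC)cc2OCOC)C1 | intermediate
27 | (2S)-flavanone, heptakis-MOM ether, bis(vinyl) | C=CCCC1=C[C@@H](c2c(OCOC)cc3c(c2OCOC)C(=O)C[C@@H](c2ccc(OCOC)cc2OCOC)O3)[C@H](C(=O)c2ccc(OCOC)c(CC=C)c2O)[C@@H](c2ccc(OCOC)cc2OCOC)C1 | intermediate
28 | bis(vinyl) octaphenol (key-step precursor) | C=CCCC1=C[C@@H](c2c(O)cc3c(c2O)C(=O)C[C@@H](c2ccc(O)cc2O)O3)[C@H](C(=O)c2ccc(O)c(CC=C)c2O)[C@@H](c2ccc(O)cc2O)C1 | intermediate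
29 | 2-methylbut-2-ene | CC=C(C)C | starting material
30 | CNP0256494.1 | CC(C)=CCCC1=C[C@@H](c2c(O)cc3c(c2O)C(=O)C[C@@H](c2ccc(O)cc2O)O3)[C@H](C(=O)c2ccc(O)c(CC=C(C)C)c2O)[C@@H](c2ccc(O)cc2O)C1 | target

## Step count and risks

Total steps: 17. Longest linear sequence: 8 steps (14 → 15 → 16 → 17 → 25 → 26 → 27 → 28 → 30, or equally 1 → 3 → 4 → 5 → 8 → 26 → 27 → 28 → 30).

Steps most likely to fail:

Step 14 (Diels–Alder). The exo/endo ratio or the facial control by the borate may be poor, or the cycloaddition may be slow if the chromone carbonyl of 25 competes for boron. Fallback: the flavanone stereocentre is installed first so that all cycloadduct isomers become separable diastereomers. The route sets out from 17 and 13, which under the Rh conditions of step 15 should give (2S)-6-iodo-5,7-bis(methoxymethoxy)-2-[2,4-bis(methoxymethoxy)phenyl]chroman-4-one F1. This is coupled with 24 at room temperature (Pd/SPhos, aqueous K3PO4) to the flavanone diene (2S)-6-[(1E)-3-methylidenehepta-1,6-dien-1-yl]-5,7-bis(methoxymethoxy)-2-[2,4-bis(methoxymethoxy)phenyl]chroman-4-one F2. Cycloaddition of F2 with 8 under B(OPh)3/BINOL promotion (the ligand hand matched to the 2S centre) and chromatographic isolation of the all-trans isomer returns to the route at 27. This fallback does not by itself raise the exo share.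

Step 15 (Rh 1,4-addition on the advanced chromone). Aryl transfer from the ortho-alkoxy boronic acid may be slow and lose out to protodeboronation, or ring opening may erode the C2 configuration. Fallback: the flavanone is closed by oxa-Michael addition instead. Starting from 26, aqueous-ethanolic KOH opens the pyranone with loss of formate to the 2-hydroxyacetophenone F3. Claisen–Schmidt condensation with 7 in the same medium gives the 2'-hydroxychalcone F4, whose only free ortho-phenol is the one that must become O1 (the other is a MOM ether), so ring closure can only give the 6-substituted flavanone. Cyclisation with a cinchona-thiourea catalyst (or NaOAc/EtOH) followed by separation of the two C2 epimers, which are diastereomers, returns to the route at 27.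

Step 17 (double cross-metathesis). The catalyst may be deactivated by the polyphenol, the substrate may be poorly soluble, the allyl group may migrate to a propenyl group, or one alkene may react incompletely; over-long acid treatment in step 16 may also epimerise the flavanone C2. Fallback: the metathesis is moved to the protected stage. Starting from 27, Grubbs II in 29/CH2Cl2 at 40 °C should give the bis-prenylated heptakis-MOM ether F5. Its MOM groups are then removed without Brønsted acid (TMSOTf, 2,2′-bipyridyl, MeCN, 0 °C; then H2O), which returns to the route at 30.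

Further compounds
F1 | step 14 | (2S)-6-iodo-5,7-bis(methoxymethoxy)-2-[2,4-bis(methoxymethoxy)phenyl]chroman-4-one | COCOc1ccc([C@@H]2CC(=O)c3c(OCOC)c(I)c(OCOC)cc3O2)c(OCOC)c1
F2 | step 14 | (2S)-6-[(1E)-3-methylidenehepta-1,6-dien-1-yl]-5,7-bis(methoxymethoxy)-2-[2,4-bis(methoxymethoxy)phenyl]chroman-4-one | C=CCCC(=C)/C=C/c1c(OCOC)cc2c(c1OCOC)C(=O)C[C@@H](c1ccc(OCOC)cc1OCOC)O2
F3 | step 15 | 2-hydroxyacetophenone from opening of the chromone of 26 | C=CCCC1=C[C@@H](c2c(OCOC)cc(O)c(C(C)=O)c2OCOC)[C@H](C(=O)c2ccc(OCOC)c(CC=C)c2O)[C@@H](c2ccc(OCOC)cc2OCOC)C1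
F4 | step 15 | 2'-hydroxychalcone from F3 and 7 | C=CCCC1=C[C@@H](c2c(OCOC)cc(O)c(C(=O)/C=C/c3ccc(OCOC)cc3OCOC)c2OCOC)[C@H](C(=O)c2ccc(OCOC)c(CC=C)c2O)[C@@H](c2ccc(OCOC)cc2OCOC)C1
F5 | step 17 | bis-prenylated heptakis-MOM ether of the target | CC(C)=CCCC1=C[C@@H](c2c(OCOC)cc3c(c2OCOC)C(=O)C[C@@H](c2ccc(OCOC)cc2OCOC)O3)[C@H](C(=O)c2ccc(OCOC)c(CC=C(C)C)c2O)[C@@H](c2ccc(OCOC)cc2OCOC)C1
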